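The route rests on cutting the C3–C4 bond of the pyranone (ring C). It uses the fact that the C4 carbonyl stands next to C3, the carbon that carries benzylic C9 and the anisyl ring B. C4 can therefore act as an acyl anion toward a C3≡C9 alkyne hung on O1 through C2. One carbene-catalysed operation forms C3–C4, closes ring C and, after a base-induced double-bond shift, gives the 3-benzylchromone. The precursor is a pentasubstituted ring A benzaldehyde with an O-(3-anisylpropargyl) ether. It already holds the O5 methyl ether and an acid-labile MOM group on O7, so only deprotection and C8 formylation follow.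

Key step: step 8

Remarks on the chemistry
- **Numbering:** chromone numbering is used, with ring A the benzo ring, ring B the anisyl ring and ring C the pyranone. In the benzaldehydes, CHO becomes C4, C1 becomes C4a, C2-O becomes O5, C3-CH3 becomes C6-CH3, C4-O becomes O7, C5-H becomes C8-H and C6-O becomes O1.
- **O5 methyl ether:** it is set before the key step. The aldehyde is then flanked by the smallest possible ortho group, and no Lewis-acid dealkylation is needed on the chromone.
- **No benzyl ethers:** their hydrogenolysis would compete with saturation of C2=C3, boron trihalides would also strip the O5 methyl group, and their phenyl rings would compete in step 2.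
- **Tether:** the link between ring A and the alkyne has two atoms (O1 and C2).
- **Stereochemistry:** the target has no stereocentre.
- **Assumption:** 2-methylresorcinol, propargyl bromide, 4-iodoanisole and all reagents named are purchased.

Step 1
Reactants: 1 2-methylresorcinol (2-methylbenzene-1,3-diol)
Product: 2 1,3-bis(methoxymethoxy)-2-methylbenzene
Conditions: NaH, MOMCl, DMF, 0 °C to rt
Reagents that add atoms: chloromethyl methyl ether (MOMCl), COCCl
Why: Williamson-type O-alkylation (MOM protection) of both phenoxides with the very reactive chloromethyl ether should be clean, and MOM is chosen because it carries no aromatic C–H that could compete in the borylation of step 2.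

Step 2
Reactants: 2 1,3-bis(methoxymethoxy)-2-methylbenzene
Product: 4 3,5-bis(methoxymethoxy)-4-methylphenol, via aryl pinacol boronate 3 (not isolated)
Conditions: [Ir(OMe)(cod)]2 (1.5 mol %), 4,4'-di-tert-butyl-2,2'-bipyridine (3 mol %), B2pin2 (1.1 equiv), THF, 80 °C; then 30 % H2O2, aq. NaOH, 0 °C
Reagents that add atoms: bis(pinacolato)diboron, CC1(C)OB(OC1(C)C)B1OC(C)(C)C(C)(C)O1 (boryl group of 3 only); hydrogen peroxide, OO (phenol oxygen of 4)
Why: Sterically controlled iridium-catalysed aromatic C–H borylation should take the only ring C–H without an ortho neighbour (para to the methyl group), and the standard alkaline peroxide oxidation of the aryl boronate (aryl shift from boron to oxygen) then gives the symmetric phenol in the same flask without touching the base-stable MOM ethers.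

Step 3
Reactants: 4 3,5-bis(methoxymethoxy)-4-methylphenol
Product: 5 6-hydroxy-2,4-bis(methoxymethoxy)-3-methylbenzaldehyde
Conditions: MgCl2, Et3N, (CH2O)n, MeCN, reflux; aq. NH4Cl
Reagents that add atoms: paraformaldehyde, as formaldehyde C=O
Why: Casnati–Skattebøl ortho-formylation, in which the chloromagnesium phenoxide (ArOMgCl) delivers bound formaldehyde only to a carbon ortho to the free OH and a second formaldehyde accepts hydride, and since the two ortho positions are related by symmetry only one aldehyde can form.

Step 4
Reactants: 5 6-hydroxy-2,4-bis(methoxymethoxy)-3-methylbenzaldehyde; 6 propargyl bromide (3-bromoprop-1-yne)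
Product: 7 2,4-bis(methoxymethoxy)-3-methyl-6-(prop-2-yn-1-yloxy)benzaldehyde
Conditions: K2CO3, DMF, rt to 50 °C
Reagents that add atoms: none
Why: Williamson ether synthesis at the only free phenol, whose hydrogen bond to the aldehyde is broken by K2CO3 in DMF, installs the O1–C2 bond and the alkyne carbons C3 and C9 with a primary propargylic bromide that cannot eliminate.

Step 5
Reactants: 7 2,4-bis(methoxymethoxy)-3-methyl-6-(prop-2-yn-1-yloxy)benzaldehyde
Product: 8 2-hydroxy-4-(methoxymethoxy)-3-methyl-6-(prop-2-yn-1-yloxy)benzaldehyde
Conditions: p-TsOH·H2O (10 mol %), MeOH–CH2Cl2, 0 °C to rt, NaHCO3 quench at the mono-cleavage stage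
Reagents that add atoms: none
Why: Carbonyl-assisted acid-catalysed acetal exchange, in which the MOM group wedged between the formyl and methyl groups is twisted out of conjugation, is protonated through the neighbouring carbonyl oxygen and leaves a phenol locked in a hydrogen bond, so it should go well before the para MOM group, while the propargyl ether is inert to dilute protic acid.

Step 6
Reactants: 8 2-hydroxy-4-(methoxymethoxy)-3-methyl-6-(prop-2-yn-1-yloxy)benzaldehyde
Product: 9 2-methoxy-4-(methoxymethoxy)-3-methyl-6-(prop-2-yn-1-yloxy)benzaldehyde
Conditions: MeI, K2CO3, DMF, rt to 40 °C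
Reagents that add atoms: iodomethane, CI
Why: Williamson methylation of the chelated, hindered phenol with the smallest electrophile in a polar aprotic solvent fixes the O5 methyl ether of the target, and the aldehyde, MOM ether and terminal alkyne are untouched by K2CO3.

Step 7
Reactants: 9 2-methoxy-4-(methoxymethoxy)-3-methyl-6-(prop-2-yn-1-yloxy)benzaldehyde; 10 4-iodoanisole
Product: 11 2-methoxy-4-(methoxymethoxy)-6-{[3-(4-methoxyphenyl)prop-2-yn-1-yl]oxy}-3-methylbenzaldehyde
Conditions: PdCl2(PPh3)2 (2 mol %), CuI (4 mol %), Et3N, THF (degassed), rt to 40 °C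
Reagents that add atoms: none
Why: Sonogashira coupling of a terminal aryl propargyl ether with an aryl iodide is the standard entry to such internal alkynes and runs near room temperature, where the aldehyde, MOM and methyl ethers are spectators.

Step 8
Reactants: 11 2-methoxy-4-(methoxymethoxy)-6-{[3-(4-methoxyphenyl)prop-2-yn-1-yl]oxy}-3-methylbenzaldehyde
Product: 14 5-methoxy-3-(4-methoxybenzyl)-7-(methoxymethoxy)-6-methyl-4H-chromen-4-one, via Breslow enaminol 12 (not isolated), via (E)-benzylidenechromanone 13 (not isolated)
Conditions: 3-ethyl-5-(2-hydroxyethyl)-4-methylthiazolium bromide (20 mol %), K2CO3 (30 mol %), 1,4-dioxane, 90 °C; then DBU (1 equiv), 90 °C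
Reagents that add atoms: none
Why: The thiazol-2-ylidene adds to the aldehyde carbon (future C4) and a proton shift gives the Breslow enaminol 12, whose nucleophilic C4 and O–H proton are delivered to the same side of the C3≡C9 triple bond in a concerted, Conia-ene-like event, after which loss of the carbene leaves the (E)-enone 13. The closest known reaction type is the carbene-catalysed intramolecular hydroacylation of unactivated, aryl-capped alkynes in O-propargyl salicylaldehydes, combined with the base isomerisation of 3-benzylidenechroman-4-ones to 3-benzylchromones. Ring C closes in the 6-exo-dig mode, because the two-atom O1–C2 link brings C3 within reach of C4, whereas attack at C9 would need a strained 7-endo geometry. No stereocentre is created, and the E geometry of 13 that results from syn addition is erased when DBU removes a C2 proton and the dienolate is reprotonated at C9, a shift driven by formation of the aromatic 4-pyranone. The step needs ring closure to outrun benzoin and Stetter pathways, which the two ortho oxygen substituents of 11 secure by blocking bimolecular attack at the carbonyl, while the small ortho methoxy group and a slim N-ethyl thiazolylidene keep that carbonyl open to the catalyst. The MOM ether, the methyl ethers and the aryl methyl group are inert to carbene and amidine base.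

Step 9
Reactants: 14 5-methoxy-3-(4-methoxybenzyl)-7-(methoxymethoxy)-6-methyl-4H-chromen-4-one
Product: 15 7-hydroxy-5-methoxy-3-(4-methoxybenzyl)-6-methyl-4H-chromen-4-one
Conditions: 3 M HCl, MeOH, 50 °C
Reagents that add atoms: none
Why: Acid-catalysed acetal exchange with methanol removes the MOM ether without reducing agents or Lewis acids, so the C2=C3 double bond, the O5 methyl ether peri to C4=O and the anisyl ether should all survive.

Step 10
Reactants: 15 7-hydroxy-5-methoxy-3-(4-methoxybenzyl)-6-methyl-4H-chromen-4-one
Product: 17 7-hydroxy-5-methoxy-3-(4-methoxybenzyl)-6-methyl-4-oxo-4H-chromene-8-carbaldehyde (target), via aldimine 16 (not isolated)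
Conditions: hexamethylenetetramine, AcOH, 100 °C; then 3 M HCl, 90 °C
Reagents that add atoms: hexamethylenetetramine, C1N2CN3CN1CN(C2)C3 (formyl carbon); water, O (formyl oxygen)
Why: Duff reaction, well established for 7-hydroxychromones, 7-hydroxyisoflavones and 7-hydroxycoumarins, in which the phenol directs the iminium electrophile from hexamethylenetetramine to its ortho position, C8 is the only free carbon of ring A (C6 is blocked by methyl), the non-phenolic ring B is not attacked in acetic acid, and acid hydrolysis of the aldimine frees the aldehyde.

Compound list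
1 | 2-methylresorcinol (2-methylbenzene-1,3-diol) | Cc1c(O)cccc1O | starting material
2 | 1,3-bis(methoxymethoxy)-2-methylbenzene | COCOc1cccc(OCOC)c1C | intermediate
3 | 2-[3,5-bis(methoxymethoxy)-4-methylphenyl]-4,4,5,5-tetramethyl-1,3,2-dioxaborolane | COCOc1cc(B2OC(C)(C)C(C)(C)O2)cc(OCOC)c1C | intermediate
4 | 3,5-bis(methoxymethoxy)-4-methylphenol | COCOc1cc(O)cc(OCOC)c1C | intermediate
5 | 6-hydroxy-2,4-bis(methoxymethoxy)-3-methylbenzaldehyde | O=Cc1c(O)cc(OCOC)c(C)c1OCOC | intermediate
6 | propargyl bromide (3-bromoprop-1-yne) | C#CCBr | starting material
7 | 2,4-bis(methoxymethoxy)-3-methyl-6-(prop-2-yn-1-yloxy)benzaldehyde | O=Cc1c(OCC#C)cc(OCOC)c(C)c1OCOC | intermediate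
8 | 2-hydroxy-4-(methoxymethoxy)-3-methyl-6-(prop-2-yn-1-yloxy)benzaldehyde | O=Cc1c(OCC#C)cc(OCOC)c(C)c1O | intermediate
9 | 2-methoxy-4-(methoxymethoxy)-3-methyl-6-(prop-2-yn-1-yloxy)benzaldehyde | O=Cc1c(OCC#C)cc(OCOC)c(C)c1OC | intermediate
10 | 4-iodoanisole | COc1ccc(I)cc1 | starting material
11 | 2-methoxy-4-(methoxymethoxy)-6-{[3-(4-methoxyphenyl)prop-2-yn-1-yl]oxy}-3-methylbenzaldehyde (key-step precursor) | O=Cc1c(OCC#Cc2ccc(OC)cc2)cc(OCOC)c(C)c1OC | intermediate
12 | Breslow enaminol: 3-ethyl-5-(2-hydroxyethyl)-4-methyl-2-[hydroxy(aryl)methylidene]-2,3-dihydrothiazole, aryl being the ring of 11 (enol geometry undefined) | CCN1C(C)=C(CCO)SC1=C(O)c1c(OCC#Cc2ccc(OC)cc2)cc(OCOC)c(C)c1OC | intermediate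
13 | (E)-5-methoxy-3-(4-methoxybenzylidene)-7-(methoxymethoxy)-6-methylchroman-4-one | COCOc1cc2OC/C(=C\c3ccc(OC)cc3)C(=O)c2c(OC)c1C | intermediate
14 | 5-methoxy-3-(4-methoxybenzyl)-7-(methoxymethoxy)-6-methyl-4H-chromen-4-one (key-step product) | COCOc1cc2occ(Cc3ccc(OC)cc3)c(=O)c2c(OC)c1C | intermediate
15 | 7-hydroxy-5-methoxy-3-(4-methoxybenzyl)-6-methyl-4H-chromen-4-one | COc1ccc(Cc2coc3cc(O)c(C)c(OC)c3c2=O)cc1 | intermediate
16 | 7-hydroxy-8-(iminomethyl)-5-methoxy-3-(4-methoxybenzyl)-6-methyl-4H-chromen-4-one (aldimine, drawn as the parent NH form) | COc1ccc(Cc2coc3c(C=N)c(O)c(C)c(OC)c3c2=O)cc1 | intermediate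
17 | 7-hydroxy-5-methoxy-3-(4-methoxybenzyl)-6-methyl-4-oxo-4H-chromene-8-carbaldehyde | COc1ccc(Cc2coc3c(C=O)c(O)c(C)c(OC)c3c2=O)cc1 | target

Total step count: 10
Longest linear sequence: 10 steps (1 → 2 → 4 → 5 → 7 → 8 → 9 → 11 → 14 → 15 → 17). Compounds 6 and 10 are purchased and enter directly.

Steps most likely to fail

**Step 8 (key step).** The carbene may add too slowly to the doubly ortho-substituted, strongly donor-substituted carbonyl. Base-induced propargyl-to-allenyl ether isomerisation or catalyst decay could then overtake ring closure. The fallback makes the same C3–C4 bond reductively instead of by umpolung.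
- It sets out from 11 with a nickel-catalysed reductive ynal cyclisation (Ni(cod)2, PBu3, Et3SiH, THF). Zerovalent nickel couples aldehyde and alkyne to an oxanickelacycle, which the silane cleaves with syn delivery of hydrogen.
- This should give the racemic triethylsilyl ether of the (E)-3-benzylidenechroman-4-ol F1.
- TBAF in THF then frees the racemic (E)-allylic alcohol F2.
- MnO2 in CH2Cl2 oxidises it to 13, which is isolated in this variant.
- DBU in warm dioxane shifts the double bond, and the route is rejoined at 14.

**Step 5.** Discrimination between the ortho and para acetals may be poor, with loss of both MOM groups or incomplete conversion at the point of quenching. The fallback gives up kinetic discrimination in deprotection and relies on selective protection instead.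
- It sets out from 7 with exhaustive MOM removal (3 M HCl, MeOH, 50 °C), which gives 2,4-dihydroxy-3-methyl-6-(prop-2-yn-1-yloxy)benzaldehyde F3.
- One equivalent of MOMCl with iPr2NEt in CH2Cl2 at 0 °C should then protect only the free 4-OH. The 2-OH is the sole ortho hydroxyl, is chelated to the aldehyde and is flanked on both sides.
- The route is rejoined at 8.

**Step 10.** Electrophilic attack at C8 of the carbonyl-deactivated phenol may be sluggish in acetic acid, and prolonged heating brings resinification. The fallback separates C–C bond formation from the adjustment of oxidation level.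
- It sets out from 15 with Mannich aminomethylation, using bis(dimethylamino)methane in refluxing 1,4-dioxane. This runs on the more nucleophilic phenol or phenoxide under non-acidic conditions and can only reach C8.
- It should give 8-[(dimethylamino)methyl]-7-hydroxy-5-methoxy-3-(4-methoxybenzyl)-6-methyl-4H-chromen-4-one F4.
- A Sommelet-type oxidation of this phenolic Mannich base (hexamethylenetetramine, AcOH, 100 °C, then aqueous HCl) converts the aminomethyl group into the aldehyde.
- The route is rejoined at 17.

Further compounds
F1 | step 8 | racemic (E)-triethyl{[5-methoxy-3-(4-methoxybenzylidene)-7-(methoxymethoxy)-6-methylchroman-4-yl]oxy}silane | COCOc1cc2OC/C(=C\c3ccc(OC)cc3)C(O[Si](CC)(CC)CC)c2c(OC)c1C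
F2 | step 8 | racemic (E)-5-methoxy-3-(4-methoxybenzylidene)-7-(methoxymethoxy)-6-methylchroman-4-ol | COCOc1cc2OC/C(=C\c3ccc(OC)cc3)C(O)c2c(OC)c1C
F3 | step 5 | 2,4-dihydroxy-3-methyl-6-(prop-2-yn-1-yloxy)benzaldehyde | O=Cc1c(OCC#C)cc(O)c(C)c1O
F4 | step 10 | 8-[(dimethylamino)methyl]-7-hydroxy-5-methoxy-3-(4-methoxybenzyl)-6-methyl-4H-chromen-4-one | COc1ccc(Cc2coc3c(CN(C)C)c(O)c(C)c(OC)c3c2=O)cc1
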